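Everything rests on cutting the dihydrofuran ring at O1–C2 and C3–C3a. This uncovers the natural chalcone isoliquiritigenin, in which the 4'-OH and C3', the ring A carbon flanked by both phenolic oxygens, behave as an aromatic enol (a 1,3-C,O-bis-nucleophile). The other piece is (S)-3,3-dimethyloxirane-2-carbaldehyde, a 1,2-bis-electrophile that already carries the C2–C3 oxygen pattern and the CMe2O unit. In one operation the magnesium phenolate adds through C3' to the aldehyde, and O4' then opens the neighbouring oxirane carbon. This creates the ring, both stereocentres and the tertiary alcohol without protecting groups. The precursor is just the unprotected chalcone plus the epoxy aldehyde, made from prenol in two steps.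

Key step: step 3

Remark: the target is numbered as a 2,3-dihydro-1-benzofuran (O1, C2, C3, C3a, C4–C7, C7a). Compounds 4–6 carry chalcone numbering, with primed atoms in ring A (the ketone-bearing ring) and unprimed atoms in ring B. Compounds 1 and 4 are taken as commercial.

Step 1
Reactants: 1 3-methylbut-2-en-1-ol (prenol)
Product: 2 [(2R)-3,3-dimethyloxiran-2-yl]methanol
Conditions: Ti(OiPr)4 (5 mol%), D-(−)-DIPT (6 mol%), t-BuOOH (1.5 equiv, anhydrous in isooctane), 4 Å MS, CH2Cl2, −20 °C; non-aqueous work-up, distillation
Reagents that add atoms: tert-butyl hydroperoxide, CC(C)(C)OO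
Why: Katsuki–Sharpless asymmetric epoxidation of a primary allylic alcohol, in which the titanium–D-(−)-tartrate complex binds the OH and delivers the peroxide oxygen to the alkene face opposite to the one chosen by L-(+)-tartrate (which gives 2S epoxy alcohols), so that C2 is set as R.

Step 2
Reactants: 2 [(2R)-3,3-dimethyloxiran-2-yl]methanol
Product: 3 (2S)-3,3-dimethyloxirane-2-carbaldehyde
Conditions: IBX (1.5 equiv), ClCH2CH2Cl, 75 °C; cool to 0 °C, filter; filtrate dried over 4 Å MS, titrated and used as a solution
Reagents that add atoms: none
Why: IBX oxidation of a primary alcohol stops at the aldehyde, leaves the oxirane untouched and gives only an insoluble by-product, and the stereocentre is not affected because an oxirane C–H is not enolised (the descriptor changes from R to S only because CHO outranks the CMe2 carbon).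

Step 3
Reactants: 4 isoliquiritigenin, (E)-1-(2,4-dihydroxyphenyl)-3-(4-hydroxyphenyl)prop-2-en-1-one; 3 (2S)-3,3-dimethyloxirane-2-carbaldehyde
Product: 7 brosimacutin G, via magnesium phenolate 5 (not isolated), via syn-epoxy alcohol 6 (not isolated)
Conditions: Mg(OMe)2 (0.55 equiv, in MeOH), THF, rt, then MeOH removed as toluene azeotrope; 3 (1.1 equiv, slow addition), ClCH2CH2Cl–THF, 4 Å MS, 0 → 40 °C; aq. NH4Cl
Reagents that add atoms: none
Why: The divalent magnesium 4'-phenolate 5 binds the aldehyde and oxirane oxygens of 3, C3' of ring A attacks the carbonyl carbon through a six-membered cyclic transition state (metal-phenolate ortho-hydroxyalkylation, an aromatic aldol addition), rearomatisation gives 6, and its O4' phenolate then opens the oxirane at the secondary carbon, the tertiary alkoxide set free passing the base on to the next molecule of 4. The closest known reaction type is the Friedel–Crafts hydroxyalkylation/epoxide-opening domino of hydroxyarenes with 2,3-epoxy aldehydes, the aromatic counterpart of the interrupted Feist–Bénary reaction. The dihydrofuran ring closes in the 5-exo-tet mode, which under basic conditions is preferred to 6-endo-tet attack at the tertiary carbon (chromane formation). C2 is controlled by the stereocentre of 3 through SN2 inversion (R oxirane carbon of 6 to 2S), and C3 by Cram-chelate addition to the aldehyde face anti to the CMe2 group, which gives the syn adduct (S carbinol) and hence the 2,3-trans ring; because the aldol step is reversible and the anti adduct could only close with C3–OH and CMe2O eclipsed, ring closure should select the same isomer. The step needs site selectivity for C3' and O4' over C5', O2' and ring B: only the most acidic 4'-OH is ionised, the 2'-OH···O=C hydrogen bond takes O2' out of play and fixes the ring A bonds so that C3' is the enolic carbon (as in Claisen rearrangements and enal chromene annulations of 2,4-dihydroxyaryl ketones), and ring B is a mono-oxygenated, much weaker carbon nucleophile. The chalcone has no enolisable C–H, so no ketone aldol can compete, and the reaction is a pure addition in which every atom of 3 and 4 ends up in 7.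

Compound list
1 | 3-methylbut-2-en-1-ol (prenol) | CC(C)=CCO | starting material
2 | [(2R)-3,3-dimethyloxiran-2-yl]methanol | OC[C@H]1OC1(C)C | intermediate
3 | (2S)-3,3-dimethyloxirane-2-carbaldehyde | O=C[C@H]1OC1(C)C | intermediate
4 | isoliquiritigenin, (E)-1-(2,4-dihydroxyphenyl)-3-(4-hydroxyphenyl)prop-2-en-1-one | O=C(/C=C/c1ccc(O)cc1)c1ccc(O)cc1O | starting material
5 | magnesium bis(4'-phenolate) of 4 | [Mg+2].[O-]c1ccc(C(=O)/C=C/c2ccc(O)cc2)c(O)c1.[O-]c1ccc(C(=O)/C=C/c2ccc(O)cc2)c(O)c1 | intermediate
6 | (E)-1-{3-[(S)-[(2R)-3,3-dimethyloxiran-2-yl](hydroxy)methyl]-2,4-dihydroxyphenyl}-3-(4-hydroxyphenyl)prop-2-en-1-one (syn-epoxy alcohol, present as its magnesium salt, drawn protonated) | O=C(/C=C/c1ccc(O)cc1)c1ccc(O)c([C@H](O)[C@H]2OC2(C)C)c1O | intermediate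
7 | brosimacutin G, (E)-1-[(2S,3S)-3,4-dihydroxy-2-(2-hydroxypropan-2-yl)-2,3-dihydro-1-benzofuran-5-yl]-3-(4-hydroxyphenyl)prop-2-en-1-one (2,3-trans) | CC(C)(O)[C@H]1Oc2ccc(C(=O)/C=C/c3ccc(O)cc3)c(O)c2[C@@H]1O | target

Total step count: 3. Longest linear sequence: 3 (1 → 2 → 3 → 7).

Steps most likely to fail

1. Step 3.
- What may go wrong: C–C bond formation at the acyl-deactivated ring A may be slower than the decay of 3 on the Lewis acidic magnesium, through oxirane rearrangement or hydride transfer from the benzylic alkoxide to a second aldehyde. Attack through ring B or C5' may compete, the chalcone may close to the flavanone by oxa-Michael addition, and facial selectivity at C3 may erode.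
- Fallback: the annulation is moved in front of the chalcone assembly. It sets out from 3, which is added slowly to an excess of the magnesium phenolate of commercial 2,4-dihydroxyacetophenone. This arene has no ring B and no enone, and it is cheap enough to be used in excess and recovered. The transient adduct 1-{3-[(S)-[(2R)-3,3-dimethyloxiran-2-yl](hydroxy)methyl]-2,4-dihydroxyphenyl}ethan-1-one F1 closes in the same flask to 1-[(2S,3S)-3,4-dihydroxy-2-(2-hydroxypropan-2-yl)-2,3-dihydro-1-benzofuran-5-yl]ethan-1-one F2. At this small, robust stage F2 can be freed from regio- or stereoisomers by chromatography or crystallisation. Claisen–Schmidt condensation of F2 with commercial 4-hydroxybenzaldehyde (KOH, EtOH–H2O, rt) then comes back to the route at 7.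

2. Step 2.
- What may go wrong: the volatile, easily hydrated aldehyde may be lost on handling, and the trisubstituted oxirane may open or rearrange thermally or under acid at 75 °C.
- Fallback: the order of oxidation and epoxidation is reversed. It sets out from 1, which MnO2 (CH2Cl2, rt) oxidises to 3-methylbut-2-enal F3. This enal is epoxidised with aqueous H2O2 under iminium–enamine catalysis by (S)-2-{bis[3,5-bis(trifluoromethyl)phenyl](trimethylsilyloxy)methyl}pyrrolidine (10 mol%, CH2Cl2, rt).
- Expected sense of induction: the β-peroxy enamine closes on the face left open by the diaryl(silyloxy)methyl group. This is the face sense of α-heterofunctionalisations of aldehydes with this catalyst, so the (S)-aldehyde should result. The sense would be checked by reduction to 2. The dried CH2Cl2 solution comes back to the route at 3.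

3. Step 1.
- What may go wrong: the small, water-soluble and volatile epoxy alcohol may be lost during isolation, and enantioselection may be incomplete with this small substrate.
- Fallback: direct isolation is replaced by catch and release through a crystalline ester. It sets out from 1. After the epoxidation the excess peroxide is reduced with P(OMe)3, and the cold mixture is treated with 4-nitrobenzoyl chloride and Et3N to give [(2R)-3,3-dimethyloxiran-2-yl]methyl 4-nitrobenzoate F4. This ester is isolated without aqueous loss and recrystallised to raise its enantiomeric purity. Methanolysis (catalytic K2CO3, MeOH, 0 °C) followed by distillation comes back to the route at 2.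

Further compounds
F1 | step 3 | 1-{3-[(S)-[(2R)-3,3-dimethyloxiran-2-yl](hydroxy)methyl]-2,4-dihydroxyphenyl}ethan-1-one | CC(=O)c1ccc(O)c([C@H](O)[C@H]2OC2(C)C)c1O
F2 | step 3 | 1-[(2S,3S)-3,4-dihydroxy-2-(2-hydroxypropan-2-yl)-2,3-dihydro-1-benzofuran-5-yl]ethan-1-one | CC(C)(O)[C@H]1Oc2ccc(C(C)=O)c(O)c2[C@@H]1O
F3 | step 2 | 3-methylbut-2-enal | CC(C)=CC=O
F4 | step 1 | [(2R)-3,3-dimethyloxiran-2-yl]methyl 4-nitrobenzoate | O=C(OC[C@H]1OC1(C)C)c1ccc(cc1)[N+](=O)[O-]
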